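(All runs are simulated from invented constants; noise was put on by code.)

The easy mistake with a protic impurity is to treat it as a spectator and compare flasks by the incoming ligand charged, which is 0.260 M in north-east and in south alike.

| flask | starting complex | incoming ligand | protic impurity | remark | time |
|---|---|---|---|---|---|
| noon | 0.20 M | 0.26 M | 0.023 M | run made earlier |  |
| autumn | 0.20 M | 0.26 M | 0.17 M | run made earlier |  |
| north-east | 0.20 M | 0.260 M | 0.0200 M |  | 8.0 min |
| west | 0.20 M | 0.260 M | 0.0600 M |  | 8.0 min |
| south | 0.20 M | 0.260 M | 0.200 M |  | 8.0 min |
| south-west | 0.20 M | 0.260 M | 0.500 M |  | 8.0 min |
| north-west | 0.20 M | 0.260 M | 1.50 M |  | 8.0 min |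

| run | time / min | complex with one exchanged / % | starting complex / % |
|---|---|---|---|
| noon | 0.667 | 19.6 | 61.7 |
| noon | 1.33 | 21.2 | 58.2 |
| noon | 3.00 | 18.2 | 60.0 |
| noon | 8.00 | 15.2 | 60.0 |
| autumn | 0.667 | 17.9 | 68.9 |
| autumn | 1.33 | 19.9 | 68.7 |
| autumn | 3.00 | 16.2 | 72.8 |
| autumn | 8.00 | 12.8 | 77.8 |

(each reading ± 0.3 percentage points)

- the numbers in the tables scatter with a standard deviation of 0.3 percentage points
- "hardly changes" means that all values lie within two and a half points (for a concentration: within two and a half percent of the largest)

- amount of complex with one exchanged at the end, in percent of the starting complex charged for north-east, west, south, south-west, north-west, in this order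
- how that number moves from the first to the last of them (rises, then falls / hardly changes / falls, then rises / falls all the way / rises all the way)

Watch the noon run in slow motion. At 0.667 min starting complex has already dropped to 61.7%, with complex with one exchanged at 19.6%, so the first exchange is quick on this clock. At 1.33 min that complex gives its highest reading, 21.2%, and by 8.00 min it reads 15.2% while starting complex reads 60.0%, so it seems to be passing into something the readings don't list. In the autumn run starting complex reads 68.7% at 1.33 min, but then it climbs to 77.8% by 8.00 min, and I read this as the impurity slowly taking incoming ligand, so that exchange runs backward.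

So I assume the impurity takes incoming ligand one for one. In north-east this leaves 0.240 M; call the incoming ligand charged less the protic impurity charged the spare ligand. It is 0.237 M at noon and 0.0900 M in autumn, where the end ratio of complex with one exchanged to starting complex reads 0.165 against 0.253 at noon.

My own reckoning draws straight lines through these two runs, for starting complex and for the ratio, both against spare ligand, and multiplies the two answers. This gives 15.2% for north-east, 14.9% for west and 11.9% for south. In south-west the spare ligand is −0.240 M, because impurity exceeds incoming ligand, which makes incoming ligand the limiting reagent of that quenching, so the lines end there and I expect a further fall in south-west and north-west.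

The forecast, made separately, gave 15.2%, 14.7%, 12.4%, 8.5% and 4%, shape falls all the way, on the ground that “the impurity seems to remove free incoming ligand”; at south its 12.4% differs from my figure.

The flasks give 15.0%, 14.9%, 11.3%, 5.57% and 3.79%, shape falls all the way, and the forecast stands within its margins on the row and on the shape.

    protic impurity + incoming ligand → quenched reagent (k = 0.179 M⁻¹ s⁻¹)
    starting complex + incoming ligand ⇌ leaving ligand + complex with one exchanged (K = 0.570, k = 0.0875 M⁻¹ s⁻¹)
    complex with one exchanged + incoming ligand ⇌ leaving ligand + complex with two exchanged (K = 0.720, k = 0.531 M⁻¹ s⁻¹)
    complex with two exchanged + incoming ligand ⇌ leaving ligand + complex with three exchanged (K = 10.7, k = 0.107 M⁻¹ s⁻¹)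

In north-east at 8.00 min, the step between starting complex and complex with one exchanged, taken by itself with both directions counted, relaxes with a half-life of 0.244 min, shorter than the 1.06 min of the step to complex with three exchanged, taken the same way, and short against the 8.0 min of the run. The spare ligand of 0.240 M stands there at 8.00 min as leaving ligand plus free incoming ligand, together 0.240 M, and in south, with spare ligand 0.0600 M, the same two sum at 80.0 min to 0.0600 M.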